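Labdane numbering is used throughout. In the target, spiro carbon C13 bears the ether oxygen O9 and adjoins the C12 ketone, a semipinacol retron. The dihydrofuran ring (C13, C14, C15, O, C16) is therefore carried as a six-membered dihydropyran that also contains C12 and is fused through a C12=C13 enol ether to the C9-spiro oxolane. Hydroxyl-directed epoxidation of this enol ether makes C14 shift from C12 to C13; one operation expels C12 from the ring (six to five), unveils the ketone and sets C13. The precursor arises from a carvone-derived 9-methylene decalin and 2H-pyran-3,5-dione by Mn(OAc)3 annulation, then CBS reduction.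

Key step: step 13

Remarks:
- Every intermediate keeps labdane numbers. Carvone C1 = C9, C2 = C8, its 2-methyl = C17, C3 = C7, C4 = C6, C5 = C5, C6 = C10, and the isopropenyl group = C4, C18, C19. O9 is the ether oxygen between C9 and C13.
- C4 forms as an epimer mixture in step 3. It is left undefined in the SMILES of 5 to 10, because step 7 planarises and resets it.
- LDA and KHMDS are used as purchased solutions.

Step 1
Reactants: 1 (R)-(−)-carvone
Product: 2 trans-6-methylcarvone (new methyl C20 on C10, anti to the isopropenyl group)
Conditions: LDA, THF, −78 °C; MeI, −78 to 0 °C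
Reagents that add atoms: iodomethane CI
Why: Kinetic enolate alkylation: LDA removes a proton from C10, the only α'-position of the cross-conjugated enone, and MeI attacks anti to the isopropenyl group, although this centre is planarised again in step 2.

Step 2
Reactants: 2 trans-6-methylcarvone; 3 1-chloro-3-iodopropane
Product: 4 quaternary enone (C10 bears C20 methyl cis and the C1–C3 chloropropyl chain trans to the C5 isopropenyl group)
Conditions: LDA, THF, −78 to 0 °C; DMPU, 3, −78 °C to rt
Reagents that add atoms: none
Why: Enolate alkylation at the iodide end of 3: the tetrasubstituted dienolate is shielded on one face by the C5 isopropenyl group, so the chain enters anti to it and C10 is set with C20 cis and C1 trans to C4, the arrangement of a trans-decalin.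

Step 3
Reactants: 4 quaternary enone
Product: 6 primary alcohol (isopropenyl turned into CH(CH3)CH2OH, 19-OH), via catechol boronate 5 (not isolated)
Conditions: catecholborane, RhCl(PPh3)3 (3 mol %), THF, rt; then H2O2, pH 7 phosphate buffer, 0 °C
Reagents that add atoms: catecholborane [H]B1Oc2ccccc2O1 (its atoms stay only in 5); hydrogen peroxide OO
Why: Rhodium-catalysed anti-Markovnikov hydroboration followed by oxidation: the catalyst directs catecholborane to the 1,1-disubstituted alkene while the s-trans cyclic enone and its hindered carbonyl stay inert, neutral peroxide avoids enone epoxidation, and the unselective C4 centre is reset in step 7.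

Step 4
Reactants: 6 primary alcohol
Product: 7 enone 19-carboxylic acid
Conditions: TEMPO (2,2,6,6-tetramethylpiperidin-1-oxyl, cat.), PhI(OAc)2, MeCN–H2O, rt
Reagents that add atoms: water O
Why: Oxoammonium oxidation (TEMPO with PhI(OAc)2 in aqueous MeCN) takes the primary alcohol through the aldehyde hydrate to the acid and leaves enone and alkyl chloride untouched.

Step 5
Reactants: 7 enone 19-carboxylic acid
Product: 9 enone 19,6β-lactone (cis-fused γ-lactone, C7=C8 enone kept), via 6α-bromide 8 (not isolated)
Conditions: NBS, AIBN (2,2'-azobis(2-methylpropionitrile), cat.), PhCF3, 80 °C; then NaHCO3, DMF, rt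
Reagents that add atoms: N-bromosuccinimide O=C1CCC(=O)N1Br (bromine stays only in 8)
Why: Wohl–Ziegler bromination abstracts the secondary γ-hydrogen at C6, whose radical is conjugated with the enone, and brominates anti to the C5 side chain, after which the carboxylate displaces the 6α-bromide with inversion (SN2, 5-exo-tet) and so sets the 6β C–O bond as a cis-fused γ-lactone.

Step 6
Reactants: 9 enone 19,6β-lactone
Product: 10 triethylsilyl enol ether (C8=C9–OSiEt3) of the lactone
Conditions: Et3SiH, RhCl(PPh3)3 (2 mol %), toluene, 50 °C
Reagents that add atoms: triethylsilane CC[SiH](CC)CC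
Why: Rhodium-catalysed 1,4-hydrosilylation of the enone with a monohydrosilane saturates C7 without hydrogenolysis of the allylic C6–O bond and stores the C9 ketone as a silyl enol ether that has no acidic C8–H in step 7.

Step 7
Reactants: 10 triethylsilyl enol ether
Product: 12 keto lactone (trans-decalin 19,6β-olide with 4α-CH3, 5α-H, 8α-CH3, 10β-CH3 and 9-oxo), via tricyclic silyl enol ether 11 (not isolated)
Conditions: KHMDS, THF–DMPU, −78 to 40 °C; then 1 M HCl, THF, rt
Reagents that add atoms: none
Why: Intramolecular lactone enolate alkylation (6-enolexo-exo-tet) closes ring A, C4 being set because C19 is tied to the 6β-oxygen and the chain hangs from C10 so that C3 can bond only on the face that leaves C18 α and C19 β, and acid hydrolysis of the silyl enol ether then delivers the ketone with the equatorial 8α-methyl group, the 8β epimer being 1,3-diaxial to C20.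

Step 8
Reactants: 12 keto lactone
Product: 13 9-methylene lactone (C9=C11H2)
Conditions: Ph3PCH3Br, KOt-Bu, toluene, 90 °C
Reagents that add atoms: methyltriphenylphosphonium bromide C[P+](c1ccccc1)(c1ccccc1)c1ccccc1.[Br-]
Why: Wittig methylenation under the forcing conditions used for hindered ketones converts C9=O, the lactone carbonyl next to quaternary C4 is too shielded to react, and base can only keep C8 in its favoured equatorial configuration.

Step 9
Reactants: 13 9-methylene lactone
Product: 14 9-methylene 6β,19-diol
Conditions: LiAlH4, THF, 0 °C to reflux; aqueous NaOH work-up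
Reagents that add atoms: none
Why: Hydride reduction of the γ-lactone to the 1,4-diol, the isolated alkene being inert to LiAlH4.

Step 10
Reactants: 14 9-methylene 6β,19-diol
Product: 15 silylene alkene (6β,19-O-di-tert-butylsilanediyl 9-methylene decalin)
Conditions: t-Bu2Si(OTf)2, 2,6-lutidine, CH2Cl2, 0 °C
Reagents that add atoms: di-tert-butylsilyl bis(trifluoromethanesulfonate) CC(C)(C)[Si](OS(=O)(=O)C(F)(F)F)(OS(=O)(=O)C(F)(F)F)C(C)(C)C
Why: Silylene formation: the axial 6β-hydroxyl and the axial C19 hydroxymethyl group lie side by side, so the bis-triflate bridges them in a seven-membered ring that masks both in one step and is later removed by fluoride under nearly neutral conditions.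

Step 11
Reactants: 15 silylene alkene; 16 2H-pyran-3,5(4H,6H)-dione
Product: 17 vinylogous ester (C9-spiro 4,5-dihydrofuran O9–C9–C11–C12=C13, fused at C12=C13 to a pyranone ring C13–C16H2–O–C15H2–C14(=O)–C12; O9 α, C11 β)
Conditions: Mn(OAc)3·2H2O (2.2 equiv), AcOH, 60 °C, argon
Reagents that add atoms: none
Why: Mn(OAc)3-mediated oxidative radical annulation of a 1,3-dione with a 1,1-disubstituted alkene to a dihydrofuran: the electrophilic C12 radical adds to the unhindered C11 terminus, the tertiary C9 radical is oxidised to the cation and the enol oxygen closes on its axial α face, opposite to the axial C20 methyl group, which sets C9 with O9 α and C11 β (the symmetry of 16 excludes regioisomers).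

Step 12
Reactants: 17 vinylogous ester
Product: 18 (14R)-allylic alcohol (14-OH on the face of the bicycle that is syn to C8)
Conditions: (R)-Me-CBS ((R)-1-methyl-3,3-diphenyltetrahydro-1H,3H-pyrrolo[1,2-c][1,3,2]oxazaborole), catecholborane, toluene, −60 to −40 °C; aqueous NaHCO3 work-up, Et3N-washed silica
Reagents that add atoms: none
Why: Corey–Bakshi–Shibata reduction: the carbonyl binds the oxazaborolidine with the substituted alkene carbon C12 as large and C15H2 as small group, so the (R)-catalyst should deliver hydride to give the (14R)-alcohol under reagent control, and catecholborane at low temperature spares the tetrasubstituted enol ether.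

Step 13
Reactants: 18 (14R)-allylic alcohol
Product: 20 dispiro hydroxy ketone (12-oxo; oxolane ring C13–C14H(OH)–C15H2–O–C16H2 with C14 syn to C10, C16 syn to C8, 14-OH cis to C12), via 12,13-epoxide 19 (not isolated)
Conditions: VO(acac)2 (5 mol %), t-BuOOH (decane), 4 Å MS, CH2Cl2, −20 to 0 °C
Reagents that add atoms: tert-butyl hydroperoxide CC(C)(C)OO
Why: The C14 hydroxyl binds the vanadium tert-butylperoxo complex and delivers oxygen to the C12=C13 enol ether on its own face, the face syn to C8, to give epoxide 19. O9 then pushes open the C13–O bond and, as the oxocarbenium ion develops, the C12–C14 bond migrates to C13 anti to the departing oxygen while the C12 alkoxide collapses to the ketone. The closest known reaction types are the hydroxyl-directed VO(acac)2/t-BuOOH epoxidation of cyclic allylic alcohols and the semipinacol rearrangement of 2-alkoxy epoxides, the oxygen counterpart of the oxidative contraction of tetrahydrocarbazoles to spiro-pseudoindoxyls. The oxirane is closed by syn oxygen transfer, and the five-membered ring C13–C14–C15–O–C16 is closed by the suprafacial 1,2-shift that forms C13–C14 and cuts C12 out of the six-membered ring, so the fused bicycle becomes the spiro pair. C13 is controlled by the temporary C14 carbinol centre through the face of epoxidation and the inversion at C13, C14 itself migrates with retention, and C12 ends as sp2. The step needs face selectivity (secured by the bound hydroxyl, since C1H2 and the C17 methyl group shield the two faces almost alike), opening at C13 rather than C12 (secured by O9) and migration of C14 rather than C11 (a C11 shift would make an oxetane and its bond lies near the nodal plane of the cation).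

Step 14
Reactants: 20 dispiro hydroxy ketone
Product: 22 silylene-protected target (C14=C15 enol ether), via sulfamate ester 21 (not isolated)
Conditions: Burgess reagent, toluene, rt to 70 °C
Reagents that add atoms: Burgess reagent CC[N+](CC)(CC)S(=O)(=O)[N-]C(=O)OC (its atoms stay only in 21)
Why: Burgess dehydration, a thermal syn elimination through the sulfamate ester: C13 is quaternary, so the only β-hydrogens are on C15 and the C14=C15 enol ether is the only possible alkene, formed without acid or strong base that would endanger the β-alkoxy ketone.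

Step 15
Reactants: 22 silylene-protected target
Product: 23 CNP0176827.1
Conditions: TBAF, AcOH (1:1), THF, 0 °C to rt
Reagents that add atoms: none
Why: Fluoride cleavage of the silylene, buffered with AcOH so that neither the acid-labile enol ether nor the base-labile β-alkoxy ketone is harmed.

Compound list
1 | (R)-(−)-carvone | CC1=CC[C@H](CC1=O)C(C)=C | starting material
2 | trans-6-methylcarvone | CC1=CC[C@H]([C@H](C)C1=O)C(C)=C | intermediate
3 | 1-chloro-3-iodopropane | ClCCCI | starting material
4 | quaternary enone (C20 cis, chloropropyl trans to isopropenyl) | CC1=CC[C@H]([C@](C)(CCCCl)C1=O)C(C)=C | intermediate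
5 | catechol boronate at C19 (not isolated) | CC1=CC[C@H]([C@](C)(CCCCl)C1=O)C(C)CB2Oc3ccccc3O2 | intermediate
6 | primary alcohol (19-OH) | CC1=CC[C@H]([C@](C)(CCCCl)C1=O)C(C)CO | intermediate
7 | enone 19-carboxylic acid | CC1=CC[C@H]([C@](C)(CCCCl)C1=O)C(C)C(=O)O | intermediate
8 | 6α-bromo enone acid (not isolated) | CC1=C[C@H](Br)[C@H]([C@](C)(CCCCl)C1=O)C(C)C(=O)O | intermediate
9 | enone 19,6β-lactone | CC1=C[C@@H](O2)[C@H]([C@](C)(CCCCl)C1=O)C(C)C2=O | intermediate
10 | triethylsilyl enol ether of the lactone | CC1=C(O[Si](CC)(CC)CC)[C@@](C)(CCCCl)[C@@H]2C(C)C(=O)O[C@@H]2C1 | intermediate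
11 | tricyclic silyl enol ether, ring A closed (not isolated) | CC1=C(O[Si](CC)(CC)CC)[C@@]2(C)CCC[C@](C)(C(=O)O3)[C@@H]2[C@H]3C1 | intermediate
12 | keto lactone (9-oxo 19,6β-olide) | C[C@@H]1C[C@@H](O3)[C@H]2[C@@](C)(C3=O)CCC[C@]2(C)C1=O | intermediate
13 | 9-methylene lactone | C[C@@H]1C[C@@H](O3)[C@H]2[C@@](C)(C3=O)CCC[C@]2(C)C1=C | intermediate
14 | 9-methylene 6β,19-diol | C[C@@H]1C[C@@H](O)[C@H]2[C@@](C)(CO)CCC[C@]2(C)C1=C | intermediate
15 | silylene alkene | C[C@@H]1C[C@@H](O3)[C@H]2[C@@](C)(CO[Si]3(C(C)(C)C)C(C)(C)C)CCC[C@]2(C)C1=C | intermediate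
16 | 2H-pyran-3,5(4H,6H)-dione | O=C1COCC(=O)C1 | starting material
17 | vinylogous ester (fused dihydrofuran–pyranone) | C[C@@H]1C[C@@H](O3)[C@H]2[C@@](C)(CO[Si]3(C(C)(C)C)C(C)(C)C)CCC[C@]2(C)[C@@]14CC5=C(O4)COCC5=O | intermediate
18 | (14R)-allylic alcohol | C[C@@H]1C[C@@H](O3)[C@H]2[C@@](C)(CO[Si]3(C(C)(C)C)C(C)(C)C)CCC[C@]2(C)[C@@]14CC5=C(O4)COC[C@@H]5O | intermediate
19 | 12,13-epoxide, oxygen syn to C8 and to 14-OH (not isolated) | C[C@@H]1C[C@@H](O3)[C@H]2[C@@](C)(CO[Si]3(C(C)(C)C)C(C)(C)C)CCC[C@]2(C)[C@@]14C[C@@]56O[C@]5(O4)COC[C@@H]6O | intermediate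
20 | dispiro hydroxy ketone | C[C@@H]1C[C@@H](O3)[C@H]2[C@@](C)(CO[Si]3(C(C)(C)C)C(C)(C)C)CCC[C@]2(C)[C@@]14CC(=O)[C@]5([C@@H](O)COC5)O4 | intermediate
21 | C14 sulfamate ester (not isolated) | C[C@@H]1C[C@@H](O3)[C@H]2[C@@](C)(CO[Si]3(C(C)(C)C)C(C)(C)C)CCC[C@]2(C)[C@@]14CC(=O)[C@]5([C@@H](OS(=O)(=O)NC(=O)OC)COC5)O4 | intermediate
22 | silylene-protected target | C[C@@H]1C[C@@H](O3)[C@H]2[C@@](C)(CO[Si]3(C(C)(C)C)C(C)(C)C)CCC[C@]2(C)[C@@]14CC(=O)[C@]5(C=COC5)O4 | intermediate
23 | CNP0176827.1 | C[C@@H]1C[C@@H](O)[C@H]2[C@@](C)(CO)CCC[C@]2(C)[C@@]12CC(=O)[C@]1(C=COC1)O2 | target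

Total step count: 15. Longest linear sequence: 15 steps, from 1.

Steps most likely to fail

**Step 13.** The Lewis-acidic vanadium may ionise the β-alkoxy allylic alcohol before oxygen transfer. The oxocarbenium ion may also lose a C16 proton or be captured by t-BuOH instead of undergoing the 1,2-shift.

The fallback sets out from 17 and comes back at 20. It keeps C14 as a ketone, so no ionisable carbinol is present and the migrating group is an acyl group.
- Compound 17 is epoxidised on the face syn to C8. The oxidant is the chiral dioxirane made from KHSO5 and the ketone catalyst 1,2:4,5-di-O-isopropylidene-β-D-erythro-2,3-hexodiulo-2,6-pyranose, or its enantiomer, whichever matches that face. This gives the β-alkoxy epoxy ketone F1.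
- BF3·OEt2 in CH2Cl2 at −78 °C then induces the classical epoxy ketone to 1,3-diketone rearrangement. C14 shifts from C12 to C13 with the same six-to-five contraction and gives the spiro diketone F2.
- NaBH4 in MeOH–CH2Cl2 at −78 °C reduces the less hindered C14 ketone, which is flanked by two α-oxygens, to 20.
- The C14 epimeric alcohol F3, if formed, is returned to F2 with Dess–Martin periodinane.

**Step 12.** Hydride transfer to the electron-rich vinylogous ester carbonyl may be sluggish. Facial selectivity may be poor. The product may also be lost by acid-catalysed allylic transposition on work-up.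

The fallback sets out from 17 and comes back at 18. It gives up reagent control.
- DIBAL-H in toluene at −78 °C gives 18 together with the C14 epimeric allylic alcohol F4.
- The two are diastereomers and are separated on Et3N-deactivated silica.
- F4 is oxidised back to 17 with MnO2 and recycled.

**Step 5.** Hydrogen abstraction may occur at the C17 methyl group. The bromide may also dehydrobrominate to a dienone before the carboxylate closes.

The fallback sets out from 7 and comes back at 9. It replaces the radical step by ionic chemistry.
- LDA (3 equiv) followed by kinetic protonation with AcOH at −78 °C moves the double bond out of conjugation. This gives the β,γ-unsaturated keto acid F5.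
- I2 and NaHCO3 in MeCN close the iodolactone F6. The iodonium ion sits on the α face and the carboxylate attacks C6 from the β face (5-exo).
- DBU eliminates the β-iodide towards C8 to give 9.

Further compounds
F1 | step 13 | β-alkoxy epoxy ketone (12,13-epoxide of 17, oxygen syn to C8) | C[C@@H]1C[C@@H](O3)[C@H]2[C@@](C)(CO[Si]3(C(C)(C)C)C(C)(C)C)CCC[C@]2(C)[C@@]14C[C@@]56O[C@]5(O4)COCC6=O
F2 | step 13 | spiro 12,14-diketone | C[C@@H]1C[C@@H](O3)[C@H]2[C@@](C)(CO[Si]3(C(C)(C)C)C(C)(C)C)CCC[C@]2(C)[C@@]14CC(=O)[C@]5(C(=O)COC5)O4
F3 | step 13 | C14 epimer of 20 | C[C@@H]1C[C@@H](O3)[C@H]2[C@@](C)(CO[Si]3(C(C)(C)C)C(C)(C)C)CCC[C@]2(C)[C@@]14CC(=O)[C@]5([C@H](O)COC5)O4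
F4 | step 12 | C14 epimer of 18 | C[C@@H]1C[C@@H](O3)[C@H]2[C@@](C)(CO[Si]3(C(C)(C)C)C(C)(C)C)CCC[C@]2(C)[C@@]14CC5=C(O4)COC[C@H]5O
F5 | step 5 | β,γ-unsaturated keto acid (C6=C7) | CC1C=C[C@H]([C@](C)(CCCCl)C1=O)C(C)C(=O)O
F6 | step 5 | 7α-iodo 19,6β-lactone | CC1[C@H](I)[C@@H](O2)[C@H]([C@](C)(CCCCl)C1=O)C(C)C2=O
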